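We decide to carry GE as a concentration, not as a percentage of X.

in all of them: Z 11 mM
- Tuesday's: X 0.20 M; E 0.24 M; run made earlier
- Sunday's: X 0.45 M; E 0.24 M; run made earlier
- flask: X 0.30 M; E 0.240 M; time 12 h

| run | time / h | GE / % | G / % |
|---|---|---|---|
| Tuesday's | 1.00 | 1.0 | 16.4 |
| Tuesday's | 2.00 | 2.1 | 28.0 |
| Tuesday's | 3.00 | 4.4 | 32.0 |
| Tuesday's | 5.00 | 11.2 | 35.6 |
| Tuesday's | 8.00 | 15.5 | 39.9 |
| Tuesday's | 15.0 | 23.3 | 42.5 |
| Sunday's | 2.50 | 2.5 | 14.8 |
| Sunday's | 5.00 | 4.4 | 18.1 |
| Sunday's | 8.00 | 7.0 | 18.5 |
| Sunday's | 10.0 | 9.8 | 19.7 |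
| Sunday's | 12.0 | 10.0 | 19.5 |
| Sunday's | 15.0 | 11.1 | 18.6 |

(readings scatter by 1 percentage point)

1. the GE standing at 12 h, as a percentage of the X charged
2. concentration of G in solution at 12 h, in percent of saturation

- solid, in amounts per volume of the solution: X
- the numbers in the tables scatter with a standard deviation of 1 percentage point
- at the start none of X is in solution
- G means what is dissolved; the solid is not counted in it
- G is what X becomes in solution

Two extreme versions of this flask can be reckoned in the head. In the first, X enters solution at once, cGE grows in step with the charge of X at the same E and Z, and GE keeps the percentage of Tuesday's run, about 20.0% between its readings. In the second, the solid feeds G just as fast as G is used, so GE is zero order in the charge of X. The quantity to carry is then cGE at 12 h, read from Sunday's run as 0.0450 M, which is 15.0% of this flask's charge.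

The runs point to the second version. At 1.00 h in Tuesday's run, G had reached 0.0328 M and GE 0.00200 M, so supply at first ran far ahead of use. G then rose ever more slowly in Tuesday's run, so supply drifted down towards use. At 8.00 h, cGE reads 0.0310 M on a charge of 0.20 M and 0.0315 M on 0.45 M. We commit to 15.0% for this flask, and expect G to stand below saturation at that time.

The forecast gives 14.2% and 95%, holding “so G is solubility-limited near 0.09 M”.

The flask gives 14.5% of GE, with G at 85.2% of saturation.

    G + E ⇌ GE (K = 8.40 M⁻¹, k = 0.00660 M⁻¹ min⁻¹)
    G + E ⇌ D (K = 470 M⁻¹, k = 0.00390 M⁻¹ min⁻¹)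
    GE + Z ⇌ D + Z, rate k3*[Z]*[GE] forward; the back reaction follows from the equilibrium constant (k = 0.0370 M⁻¹ min⁻¹)
    X ⇌ G, rate k4*(cs4 - [G]) while solid is left; crystals form when [G] > cs4 (solubility = 0.100 M, k = 0.00790 min⁻¹)

At 12.0 h in this flask, G is made 1.14 times as fast as it is used, each step taken net. Our cGE, divided by this flask's charge, gave 15.0%. In the neighbour charged with 0.75 M of X, the same cGE gives 6.00%, and that flask stands at 5.79%.

(Readings and results stem from a simulated flask on assumed constants; the scatter is artificial.)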